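**Plan**

- Locants used here: oxolane O1, C2 (aryl-bearing), C3 (acyloxymethyl-bearing), C4 (arylmethyl-bearing), C5. The target is (2S,3R,4R), i.e. 2,3-trans and 3,4-cis.
- Cuts, in retrosynthetic order: the ester C–O bond and the two phenol O–benzyl bonds; the C3–C4 ring bond; the O1–C5 ether bond; the oxirane oxygen and the C2–vinyl bond. Both halves go back to O-benzylvanillin.
- Enabling feature: C3 carries a CH2–O group and C4 an arylmethyl group, with O1 joining C2 to C5. C3–CH2O is therefore read as an opened oxirane (a β-oxygenated C3 radical) and C4–CH2Ar as a styrene that has accepted that radical, so the precursor is an epoxy cinnamyl ether.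
- Forward: vinyl addition; kinetic resolution to the epoxy alcohol, while the unreacted enantiomer is turned into the cinnamyl bromide; ether formation (O1–C5); strain-release radical closure of the oxolane, the only ring made (step 5); acylation; debenzylation.
- Stereochemistry: C2 from the tartrate-controlled kinetic resolution; C3 and C4 from C2 through the chair-like 5-exo transition state.

Key step: step 5

**Route**

Step 1
Reactants: 1 4-(benzyloxy)-3-methoxybenzaldehyde (O-benzylvanillin)
Product: 3 rac-1-[4-(benzyloxy)-3-methoxyphenyl]prop-2-en-1-ol, via bromomagnesium alkoxide 2 (not isolated)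
Conditions: CH2=CHMgBr (1.2 equiv), THF, 0 °C; then H2O, sat. aq. NH4Cl
Reagents that add atoms: vinylmagnesium bromide, C=C[Mg]Br
Why: Grignard 1,2-addition of the vinyl nucleophile to the aryl aldehyde should give the secondary allylic alcohol as a racemate, which is intended because step 2 resolves the new stereocentre and step 3 erases it.

Step 2
Reactants: 3 rac-1-[4-(benzyloxy)-3-methoxyphenyl]prop-2-en-1-ol
Product: 4 (R)-[4-(benzyloxy)-3-methoxyphenyl][(2S)-oxiran-2-yl]methanol (anti epoxy alcohol)
Conditions: Ti(OiPr)4 (0.1 equiv), D-(−)-diisopropyl tartrate [(2S,3S), 0.15 equiv], t-BuOOH (0.45 equiv, isooctane), 4 Å molecular sieves, CH2Cl2, −20 °C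
Reagents that add atoms: tert-butyl hydroperoxide, CC(C)(C)OO
Why: Sharpless kinetic resolution (titanium–tartrate asymmetric epoxidation of a secondary allylic alcohol) should epoxidise the (S)-enantiomer of 3 much faster and anti-selectively with the D-(−)-tartrate, so that below half conversion the epoxy alcohol carries the future C2 centre in high enantiomeric purity (its descriptor becomes R only because the oxirane carbon now outranks the aryl group), while the untouched (R)-enantiomer of 3 is recovered for step 3.

Step 3
Reactants: 3 rac-1-[4-(benzyloxy)-3-methoxyphenyl]prop-2-en-1-ol (fresh racemate or the enantiomer left unreacted in step 2)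
Product: 5 1-(benzyloxy)-4-[(1E)-3-bromoprop-1-en-1-yl]-2-methoxybenzene
Conditions: PBr3 (0.4 equiv), Et2O, 0 °C; used at once without storage
Reagents that add atoms: phosphorus tribromide, BrP(Br)Br
Why: Bromination of an aryl vinyl carbinol with PBr3 should proceed with allylic transposition (SN1/SN2′ through the aryl-stabilised allyl cation) to the conjugated, thermodynamically preferred (E)-cinnamyl bromide, so either enantiomer of 3 is a suitable feed and the resolution of step 2 divides the racemate into the two coupling partners.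

Step 4
Reactants: 4 (R)-[4-(benzyloxy)-3-methoxyphenyl][(2S)-oxiran-2-yl]methanol; 5 1-(benzyloxy)-4-[(1E)-3-bromoprop-1-en-1-yl]-2-methoxybenzene
Product: 7 (2S)-2-[(R)-[4-(benzyloxy)-3-methoxyphenyl]{[(2E)-3-[4-(benzyloxy)-3-methoxyphenyl]prop-2-en-1-yl]oxy}methyl]oxirane, via sodium alkoxide 6 (not isolated)
Conditions: NaH (1.1 equiv), THF, 0 °C; then 5, Bu4NI (cat.), 0 °C to rt
Reagents that add atoms: none
Why: Williamson ether synthesis, in which the sodium alkoxide displaces the primary allylic bromide by SN2 to form the O1–C5 bond, low temperature and iodide catalysis keeping alkylation ahead of epoxide migration, with the carbinol stereocentre not involved.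

Step 5
Reactants: 7 (2S)-2-[(R)-[4-(benzyloxy)-3-methoxyphenyl]{[(2E)-3-[4-(benzyloxy)-3-methoxyphenyl]prop-2-en-1-yl]oxy}methyl]oxirane
Product: 9 [(2S,3R,4R)-2-[4-(benzyloxy)-3-methoxyphenyl]-4-{[4-(benzyloxy)-3-methoxyphenyl]methyl}oxolan-3-yl]methanol, via bis(titanocene chloride) cyclisation adduct 8 (not isolated)
Conditions: Cp2TiCl2 (2.5 equiv), Zn dust, THF, rt (green Cp2TiCl solution), added slowly to 7 in THF, rt; then 1 M aq. HCl, 0 °C
Reagents that add atoms: none
Why: Cp2TiCl (trivalent titanium) transfers one electron to the oxirane oxygen and the strained ring opens homolytically at its more substituted C–O bond, giving a β-titanoxy secondary radical at C3 that adds to the styrene-type alkene to form the C3–C4 bond, after which the benzylic radical is captured by a second Cp2TiCl and the C–Ti and O–Ti bonds of 8 are protonated on work-up. The closest known reaction type is the titanocene-mediated reductive epoxide opening with radical cyclisation (Nugent–RajanBabu reaction), which has close precedent on epoxy cinnamyl ethers of this lignan class. The oxolane is closed in the 5-exo-trig mode. C3 and C4 are both controlled by the C2 stereocentre through a chair-like transition state in which the C2 aryl group and the C3 CH2O[Ti] group are pseudo-equatorial (2,3-trans) and the substituent on the radical carbon and the new arylmethyl group end up cis (3,4-cis); the configuration of the oxirane carbon is irrelevant because C3 becomes planar. The step needs regioselective opening to the secondary rather than the primary radical, which radical stability secures, and it needs cyclisation to outrun reduction of the open radical, which the aryl-conjugated acceptor and a low titanium concentration (slow addition) should secure. Benzyl ethers, aryl ethers and the C2–O1 benzylic ether are inert to Cp2TiCl.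

Step 6
Reactants: 9 [(2S,3R,4R)-2-[4-(benzyloxy)-3-methoxyphenyl]-4-{[4-(benzyloxy)-3-methoxyphenyl]methyl}oxolan-3-yl]methanol
Product: 10 [(2S,3R,4R)-2-[4-(benzyloxy)-3-methoxyphenyl]-4-{[4-(benzyloxy)-3-methoxyphenyl]methyl}oxolan-3-yl]methyl 3-methylbutanoate
Conditions: isovaleryl chloride (1.2 equiv), Et3N, DMAP (cat.), CH2Cl2, 0 °C
Reagents that add atoms: 3-methylbutanoyl chloride (isovaleryl chloride), CC(C)CC(Cl)=O
Why: DMAP-catalysed acylation with an acid chloride should esterify the only free hydroxyl group, the primary alcohol unveiled in step 5, because both phenols are still benzyl ethers, and no stereocentre is touched.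

Step 7
Reactants: 10 [(2S,3R,4R)-2-[4-(benzyloxy)-3-methoxyphenyl]-4-{[4-(benzyloxy)-3-methoxyphenyl]methyl}oxolan-3-yl]methyl 3-methylbutanoate
Product: 11 [(2S,3R,4R)-2-(4-hydroxy-3-methoxyphenyl)-4-[(4-hydroxy-3-methoxyphenyl)methyl]oxolan-3-yl]methyl 3-methylbutanoate, (+)-9'-isovaleroxylariciresinol
Conditions: H2 (1 atm), 10% Pd/C, EtOAc, rt; stopped after uptake of two equivalents of H2
Reagents that add atoms: none
Why: Catalytic hydrogenolysis of the two aryl benzyl ethers should, under neutral conditions in ethyl acetate, be much faster than cleavage of the ring C2–O1 benzylic bond and leaves the ester and all three stereocentres untouched.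

**Compound list**

1 | 4-(benzyloxy)-3-methoxybenzaldehyde (O-benzylvanillin) | COc1cc(C=O)ccc1OCc1ccccc1 | starting material
2 | bromomagnesium 1-[4-(benzyloxy)-3-methoxyphenyl]prop-2-en-1-olate, racemic (not isolated) | C=CC(O[Mg]Br)c1ccc(OCc2ccccc2)c(OC)c1 | intermediate
3 | rac-1-[4-(benzyloxy)-3-methoxyphenyl]prop-2-en-1-ol | C=CC(O)c1ccc(OCc2ccccc2)c(OC)c1 | intermediate
4 | (R)-[4-(benzyloxy)-3-methoxyphenyl][(2S)-oxiran-2-yl]methanol | O[C@H](c1ccc(OCc2ccccc2)c(OC)c1)[C@@H]1CO1 | intermediate
5 | 1-(benzyloxy)-4-[(1E)-3-bromoprop-1-en-1-yl]-2-methoxybenzene | COc1cc(/C=C/CBr)ccc1OCc1ccccc1 | intermediate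
6 | sodium (R)-[4-(benzyloxy)-3-methoxyphenyl][(2S)-oxiran-2-yl]methanolate (not isolated) | [Na+].[O-][C@H](c1ccc(OCc2ccccc2)c(OC)c1)[C@@H]1CO1 | intermediate
7 | (2S)-2-[(R)-[4-(benzyloxy)-3-methoxyphenyl]{[(2E)-3-[4-(benzyloxy)-3-methoxyphenyl]prop-2-en-1-yl]oxy}methyl]oxirane | COc1cc(/C=C/CO[C@H](c2ccc(OCc3ccccc3)c(OC)c2)[C@@H]2CO2)ccc1OCc1ccccc1 | intermediate
8 | cyclised oxolane carrying a Cp2TiCl group on the oxygen of the C3 CH2O arm and a Cp2TiCl group on the benzylic carbon of the C4 side chain (not isolated; Cp drawn σ-bonded) | COc1cc(C([Ti](Cl)(C5C=CC=C5)C6C=CC=C6)[C@H]2CO[C@H](c3ccc(OCc4ccccc4)c(OC)c3)[C@H]2CO[Ti](Cl)(C7C=CC=C7)C8C=CC=C8)ccc1OCc1ccccc1 | intermediate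
9 | [(2S,3R,4R)-2-[4-(benzyloxy)-3-methoxyphenyl]-4-{[4-(benzyloxy)-3-methoxyphenyl]methyl}oxolan-3-yl]methanol | COc1cc(C[C@H]2CO[C@H](c3ccc(OCc4ccccc4)c(OC)c3)[C@H]2CO)ccc1OCc1ccccc1 | intermediate
10 | [(2S,3R,4R)-2-[4-(benzyloxy)-3-methoxyphenyl]-4-{[4-(benzyloxy)-3-methoxyphenyl]methyl}oxolan-3-yl]methyl 3-methylbutanoate | COc1cc(C[C@H]2CO[C@H](c3ccc(OCc4ccccc4)c(OC)c3)[C@H]2COC(=O)CC(C)C)ccc1OCc1ccccc1 | intermediate
11 | [(2S,3R,4R)-2-(4-hydroxy-3-methoxyphenyl)-4-[(4-hydroxy-3-methoxyphenyl)methyl]oxolan-3-yl]methyl 3-methylbutanoate, (+)-9'-isovaleroxylariciresinol | COc1cc(C[C@H]2CO[C@H](c3ccc(O)c(OC)c3)[C@H]2COC(=O)CC(C)C)ccc1O | target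

**Step count**

Total step count: 7. Longest linear sequence: 6 steps (steps 1, 2, 4, 5, 6, 7); step 3 is the side branch.

**Steps most likely to fail**

Step 5. The 5-exo closure may discriminate the two faces of the alkene at C4 too weakly, and the open C3 radical may be reduced by titanium before it closes. The fallback sets out from 4 and comes back at 11; it moves control of C4 from the radical step to a hydrogenation.
- 4 is O-alkylated with propargyl bromide (NaH, THF, 0 °C) to the epoxy propargyl ether F1.
- Sonogashira coupling of F1 (PdCl2(PPh3)2, CuI, Et3N) with 1-(benzyloxy)-4-iodo-2-methoxybenzene F2 should give the aryl alkyne epoxy ether F3. F2 is made from commercial 4-iodo-2-methoxyphenol with benzyl bromide and K2CO3.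
- The same Cp2TiCl opening (Cp2TiCl2, Zn, THF) is then expected to close 5-exo-dig onto the alkyne, where no C4 stereocentre is formed. This should give the 2,3-trans 4-benzylidene oxolane alcohol F4; its alkene geometry is immaterial.
- Acylation as in step 6 gives its 3-methylbutanoate F5.
- Hydrogenation over Pd/C in EtOAc should deliver hydrogen to the exocyclic alkene from the face opposite the neighbouring C3 acyloxymethyl group (3,4-cis) and remove both benzyl groups in the same operation, arriving at 11.

Step 4. The alkoxide may trigger epoxide migration (Payne rearrangement) before O-alkylation, and the electron-rich allylic bromide may ionise and decompose before it is consumed. The fallback sets out from 3 and 4 and comes back at 7; it replaces the SN2 displacement by a palladium-catalysed allylic etherification (Tsuji–Trost type) that needs neither a free alkali alkoxide nor the bromide.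
- 3 is acetylated (Ac2O, pyridine, DMAP) to the allylic acetate F6.
- 4 is converted with Et2Zn (0.5 equiv, THF) into the zinc alkoxide F7.
- F6 and F7 are coupled with Pd(OAc)2 and 2-(di-tert-butylphosphino)biphenyl in THF at rt. Oxidative addition to zerovalent palladium gives the 1-aryl-π-allyl complex, and attack of the zinc alkoxide at the unsubstituted terminus should give the linear (E)-cinnamyl ether 7.

Step 2. The rate difference between the two enantiomers may be too small at useful conversion, so that the epoxy alcohol is formed with eroded enantiomeric purity. The fallback sets out from 3 and comes back at 4; it separates the enantiomers enzymatically first and then uses the epoxidation as a second, matched selection.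
- Candida antarctica lipase B with vinyl acetate in tert-butyl methyl ether at rt should acetylate the (R)-enantiomer to the (R)-acetate F9 and leave the (S)-alcohol F8, which is separated by chromatography.
- F8 is epoxidised to full conversion with Ti(OiPr)4, D-(−)-diisopropyl tartrate and t-BuOOH (matched pair, anti-selective) to give 4.

**Further compounds**

F1 | step 5 | (2S)-2-[(R)-[4-(benzyloxy)-3-methoxyphenyl](prop-2-yn-1-yloxy)methyl]oxirane | C#CCO[C@H](c1ccc(OCc2ccccc2)c(OC)c1)[C@@H]1CO1
F2 | step 5 | 1-(benzyloxy)-4-iodo-2-methoxybenzene | COc1cc(I)ccc1OCc1ccccc1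
F3 | step 5 | (2S)-2-[(R)-[4-(benzyloxy)-3-methoxyphenyl]({3-[4-(benzyloxy)-3-methoxyphenyl]prop-2-yn-1-yl}oxy)methyl]oxirane | COc1cc(C#CCO[C@H](c2ccc(OCc3ccccc3)c(OC)c2)[C@@H]2CO2)ccc1OCc1ccccc1
F4 | step 5 | [(2S,3R)-2-[4-(benzyloxy)-3-methoxyphenyl]-4-{[4-(benzyloxy)-3-methoxyphenyl]methylidene}oxolan-3-yl]methanol | COc1cc(C=C2CO[C@H](c3ccc(OCc4ccccc4)c(OC)c3)[C@H]2CO)ccc1OCc1ccccc1
F5 | step 5 | [(2S,3R)-2-[4-(benzyloxy)-3-methoxyphenyl]-4-{[4-(benzyloxy)-3-methoxyphenyl]methylidene}oxolan-3-yl]methyl 3-methylbutanoate | COc1cc(C=C2CO[C@H](c3ccc(OCc4ccccc4)c(OC)c3)[C@H]2COC(=O)CC(C)C)ccc1OCc1ccccc1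
F6 | step 4 | rac-1-[4-(benzyloxy)-3-methoxyphenyl]prop-2-en-1-yl acetate | C=CC(OC(C)=O)c1ccc(OCc2ccccc2)c(OC)c1
F7 | step 4 | zinc bis{(R)-[4-(benzyloxy)-3-methoxyphenyl][(2S)-oxiran-2-yl]methanolate} | [Zn+2].[O-][C@H](c1ccc(OCc2ccccc2)c(OC)c1)[C@@H]1CO1.[O-][C@H](c1ccc(OCc2ccccc2)c(OC)c1)[C@@H]1CO1
F8 | step 2 | (S)-1-[4-(benzyloxy)-3-methoxyphenyl]prop-2-en-1-ol | C=C[C@H](O)c1ccc(OCc2ccccc2)c(OC)c1
F9 | step 2 | (R)-1-[4-(benzyloxy)-3-methoxyphenyl]prop-2-en-1-yl acetate | C=C[C@@H](OC(C)=O)c1ccc(OCc2ccccc2)c(OC)c1
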